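**Retrosynthetic overview**

1. The target is an enolised 2-acyl-6,6-diprenylcyclohexane-1,3,5-trione (ring C1–C6) with a (1S,2R,5R)-cyclopentylmethyl arm at C4. The ring is cut at C1–C2 and C4–C5, giving 2,2-diprenylmalonyl dichloride 19 and β-diketone 13, which are joined by a [3+3] double C-acylation whose ring closure copies the Claisen cyclisation of a tetraketide.
2. Enabling feature: C6 is a quaternary sp3 carbon between the carbonyl carbons C1 and C5, so C5–C6–C1 is a hidden, non-enolisable malonyl unit. C2–C3–C4 plus the isobutyryl carbonyl is a β-diketone whose central (C2) and terminal (C4) carbons are the two nucleophilic sites of its 1,3-dianion.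
3. Diketone 13 comes from a crossed Claisen condensation of ester 11 with 3-methylbutan-2-one. Ester 11 comes from vinyl oxirane 8 by palladium/formate hydrogenolysis with inversion (C–H anti to the tertiary oxygen), silylation and CuH 1,4-reduction.
4. Oxirane 8 comes from commercial (4R)-limonene oxide (chiral pool) by periodate cleavage, aldol condensation to the cyclopentene, directed epoxidation anti to the isopropenyl group, and oxidation/Wittig olefination.
5. Ring order: cyclopentane first (step 2), oxirane as a temporary ring (steps 4 to 6), six-membered trione ring last (step 13), then desilylation.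

Key step: step 13

Remark: the trione is drawn as the enol tautomer of the target SMILES; tautomers of 13, 20, 21 and 22 interconvert and are treated as one compound. Ring numbering of the target: C1 ring ketone, C2 acyl-bearing carbon, C3 enol carbon, C4 carbon bearing the cyclopentylmethyl group, C5 enol carbon, C6 diprenyl carbon.

**Route**

Step 1
Reactants: 1 (4R)-limonene 1,2-oxide (commercial cis/trans mixture at the oxirane)
Product: 2 (3R)-6-oxo-3-(prop-1-en-2-yl)heptanal
Conditions: H5IO6 (1.1 equiv), THF/H2O, 0 °C to rt
Reagents that add atoms: water, O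
Why: Periodic acid hydrolyses the oxirane to the diol in the flask and cleaves it (Malaprade-type glycol cleavage), so both oxirane diastereomers should converge on one keto aldehyde while the isopropenyl-bearing stereocentre is untouched.

Step 2
Reactants: 2 (3R)-6-oxo-3-(prop-1-en-2-yl)heptanal
Product: 3 (5S)-2-methyl-5-(prop-1-en-2-yl)cyclopent-1-ene-1-carbaldehyde
Conditions: piperidine (cat.), AcOH (cat.), toluene, 80 °C
Reagents that add atoms: none
Why: Amine-catalysed intramolecular aldol condensation (the enamine of the aldehyde adds 5-exo to the methyl ketone, then water is lost) should give the formylcyclopentene; the stereocentre is not on an enolisable or vinylogous position and should stay intact.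

Step 3
Reactants: 3 (5S)-2-methyl-5-(prop-1-en-2-yl)cyclopent-1-ene-1-carbaldehyde
Product: 4 [(5S)-2-methyl-5-(prop-1-en-2-yl)cyclopent-1-en-1-yl]methanol
Conditions: NaBH4, CeCl3·7H2O, MeOH, 0 °C
Reagents that add atoms: none
Why: Luche reduction should deliver hydride 1,2 to the enal and give the allylic alcohol without touching either alkene.

Step 4
Reactants: 4 [(5S)-2-methyl-5-(prop-1-en-2-yl)cyclopent-1-en-1-yl]methanol
Product: 5 [(1R,2S,5R)-5-methyl-2-(prop-1-en-2-yl)-6-oxabicyclo[3.1.0]hexan-1-yl]methanol (oxirane oxygen anti to the isopropenyl group)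
Conditions: VO(acac)2 (cat.), t-BuOOH, CH2Cl2, 0 °C to rt
Reagents that add atoms: tert-butyl hydroperoxide, CC(C)(C)OO
Why: Hydroxyl-directed vanadium-catalysed epoxidation should react only at the allylic alcohol alkene (the isopropenyl group has no directing hydroxyl), and the adjacent isopropenyl substituent should steer the oxygen to the opposite ring face, which sets both oxirane carbons.

Step 5
Reactants: 5 [(1R,2S,5R)-5-methyl-2-(prop-1-en-2-yl)-6-oxabicyclo[3.1.0]hexan-1-yl]methanol; 6 methyl 2-(triphenylphosphoranylidene)acetate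
Product: 8 methyl (2E)-3-[(1S,2S,5R)-5-methyl-2-(prop-1-en-2-yl)-6-oxabicyclo[3.1.0]hexan-1-yl]prop-2-enoate, via epoxy aldehyde 7 (not isolated)
Conditions: PhI(OAc)2, TEMPO (cat.), CH2Cl2, rt; then 6, rt
Reagents that add atoms: none
Why: Oxoammonium (TEMPO) oxidation of the primary alcohol gives the non-enolisable epoxy aldehyde, which should undergo Wittig olefination with the stabilised ylide in the same flask to the E-enoate without touching the oxirane.

Step 6
Reactants: 8 methyl (2E)-3-[(1S,2S,5R)-5-methyl-2-(prop-1-en-2-yl)-6-oxabicyclo[3.1.0]hexan-1-yl]prop-2-enoate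
Product: 9 methyl (2E)-3-[(1S,2R,5R)-2-hydroxy-2-methyl-5-(prop-1-en-2-yl)cyclopentyl]prop-2-enoate
Conditions: Pd2(dba)3·CHCl3 (cat.), n-Bu3P (1 per Pd), HCO2H, Et3N, 1,4-dioxane, rt
Reagents that add atoms: none
Why: Palladium-catalysed formate hydrogenolysis of an alkenyloxirane (Tsuji-type allylic hydrogenolysis): zerovalent palladium ionises the allylic C–O bond with inversion and the formate-derived hydride passes from palladium to the more substituted allyl terminus on the same face, so the new C–H should lie anti to the retained tertiary alkoxide, placing the side chain cis to the hydroxyl and trans to the isopropenyl group.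

Step 7
Reactants: 9 methyl (2E)-3-[(1S,2R,5R)-2-hydroxy-2-methyl-5-(prop-1-en-2-yl)cyclopentyl]prop-2-enoate
Product: 10 methyl (2E)-3-[(1S,2R,5R)-2-methyl-5-(prop-1-en-2-yl)-2-(triethylsilyloxy)cyclopentyl]prop-2-enoate
Conditions: Et3SiOTf, 2,6-lutidine, CH2Cl2, −78 to 0 °C
Reagents that add atoms: triethylsilyl trifluoromethanesulfonate, CC[Si](CC)(CC)OS(=O)(=O)C(F)(F)F
Why: Silyl triflate with a hindered pyridine base is the standard silylation of a tertiary alcohol and should mask the hydroxyl against the strongly basic acylation steps.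

Step 8
Reactants: 10 methyl (2E)-3-[(1S,2R,5R)-2-methyl-5-(prop-1-en-2-yl)-2-(triethylsilyloxy)cyclopentyl]prop-2-enoate
Product: 11 methyl 3-[(1S,2R,5R)-2-methyl-5-(prop-1-en-2-yl)-2-(triethylsilyloxy)cyclopentyl]propanoate
Conditions: Cu(OAc)2·H2O (cat.), 1,2-bis(diphenylphosphino)benzene (cat.), (MeO)2MeSiH, t-BuOH, toluene, rt
Reagents that add atoms: none
Why: Phosphine-ligated CuH conjugate reduction should saturate only the enoate, leaving the isolated isopropenyl alkene and the silyl ether untouched.

Step 9
Reactants: 11 methyl 3-[(1S,2R,5R)-2-methyl-5-(prop-1-en-2-yl)-2-(triethylsilyloxy)cyclopentyl]propanoate; 12 3-methylbutan-2-one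
Product: 13 2-methyl-7-[(1S,2R,5R)-2-methyl-5-(prop-1-en-2-yl)-2-(triethylsilyloxy)cyclopentyl]heptane-3,5-dione
Conditions: 12 (3 equiv), LiN(i-Pr)2 (3 equiv), THF, −78 °C; then 11, −78 °C to rt; aq. NH4Cl
Reagents that add atoms: none
Why: Crossed Claisen condensation of the kinetic (methyl-side) lithium enolate of the ketone with the methyl ester, driven by deprotonation of the β-diketone formed, should give the diketone.

Step 10
Reactants: 14 dimethyl malonate; 15 1-bromo-3-methylbut-2-ene (prenyl bromide)
Product: 17 dimethyl 2,2-bis(3-methylbut-2-en-1-yl)malonate, via dimethyl prenylmalonate 16 (not isolated)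
Conditions: NaH (2.3 equiv), 15 (2.2 equiv), THF/DMF, 0 °C to rt
Reagents that add atoms: none
Why: Two successive SN2 alkylations of the malonate enolate with a reactive allylic bromide should install both prenyl groups on the future quaternary carbon.

Step 11
Reactants: 17 dimethyl 2,2-bis(3-methylbut-2-en-1-yl)malonate
Product: 18 2,2-bis(3-methylbut-2-en-1-yl)malonic acid
Conditions: KOH, MeOH/H2O, reflux; then cold aq. HCl to pH 2
Reagents that add atoms: potassium hydroxide, [K+].[OH-]
Why: Saponification of the hindered diester followed by cold acidification should give the disubstituted malonic acid, which does not decarboxylate at these temperatures.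

Step 12
Reactants: 18 2,2-bis(3-methylbut-2-en-1-yl)malonic acid
Product: 19 2,2-bis(3-methylbut-2-en-1-yl)malonyl dichloride
Conditions: (COCl)2, DMF (cat.), CH2Cl2, 0 °C to rt; evaporation, used crude
Reagents that add atoms: oxalyl chloride, ClC(=O)C(=O)Cl
Why: Vilsmeier-type activation converts both carboxyl groups into acid chlorides with only volatile by-products; the diacid chloride has no α-hydrogen and cannot form a ketene.

Step 13
Reactants: 13 2-methyl-7-[(1S,2R,5R)-2-methyl-5-(prop-1-en-2-yl)-2-(triethylsilyloxy)cyclopentyl]heptane-3,5-dione; 19 2,2-bis(3-methylbut-2-en-1-yl)malonyl dichloride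
Product: 21 3,5-dihydroxy-4-{[(1S,2R,5R)-2-methyl-5-(prop-1-en-2-yl)-2-(triethylsilyloxy)cyclopentyl]methyl}-2-(2-methylpropanoyl)-6,6-bis(3-methylbut-2-en-1-yl)cyclohexa-2,4-dien-1-one, via triketo acid chloride enolate 20 (not isolated)
Conditions: 13, LiN(i-Pr)2 (4.2 equiv), THF (0.02 M), −78 to 0 °C; then 19 (1.1 equiv), slow addition, −78 °C to rt; cold aq. HCl
Reagents that add atoms: none
Why: The amide base turns 13 into its 1,3-dianion (the methylene next to the side chain is deprotonated in preference to the isopropyl methine), and the more basic terminal carbanion attacks one C(=O)Cl of 19 to form the ring bond C4–C5. The tethered acid chloride 20, kept as a dienolate by the excess base, then closes by attack of the central diketonate carbon on the second C(=O)Cl to form the ring bond C1–C2, a 6-exo-trig C-acylation that builds the complete six-membered ring. The closest known reaction types are the α,α'-diacylation of ketone enol derivatives by malonyl dichlorides (Effenberger-type cyclisation to cyclohexane-1,3,5-triones), the terminal acylation of β-diketone dianions, and the Claisen cyclisation of a tetraketide used in the biosynthesis of acylphloroglucinols. No stereocentre is formed, because C6 carries two identical prenyl groups, and the three cyclopentane centres are remote and not enolisable. The step needs terminal over central first acylation (secured by the reactivity order of the dianion), ring closure over a second intermolecular acylation (secured by the gem-diprenyl Thorpe–Ingold effect, dilution and slow addition), and C- over O-acylation in the closure (favoured by lithium chelation of the diketonate oxygens and by the drain of the C-acylated trione as its doubly deprotonated vinylogous acid). The excess base also keeps the acidic products from quenching unreacted dianion.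

Step 14
Reactants: 21 3,5-dihydroxy-4-{[(1S,2R,5R)-2-methyl-5-(prop-1-en-2-yl)-2-(triethylsilyloxy)cyclopentyl]methyl}-2-(2-methylpropanoyl)-6,6-bis(3-methylbut-2-en-1-yl)cyclohexa-2,4-dien-1-one
Product: 22 3,5-dihydroxy-4-{[(1S,2R,5R)-2-hydroxy-2-methyl-5-(prop-1-en-2-yl)cyclopentyl]methyl}-2-(2-methylpropanoyl)-6,6-bis(3-methylbut-2-en-1-yl)cyclohexa-2,4-dien-1-one (CNP0290578.2)
Conditions: HF·pyridine, pyridine, THF, 0 °C to rt
Reagents that add atoms: none
Why: Fluoride-driven cleavage of the tertiary triethylsilyl ether under buffered conditions should free the hydroxyl without dehydrating it or affecting the enolised trione and the three alkenes.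

**Compound list**

1 | (4R)-limonene 1,2-oxide, (4R)-1-methyl-4-(prop-1-en-2-yl)-7-oxabicyclo[4.1.0]heptane (cis/trans mixture) | C=C(C)[C@@H]1CCC2(C)OC2C1 | starting material
2 | (3R)-6-oxo-3-(prop-1-en-2-yl)heptanal | C=C(C)[C@@H](CC=O)CCC(C)=O | intermediate
3 | (5S)-2-methyl-5-(prop-1-en-2-yl)cyclopent-1-ene-1-carbaldehyde | C=C(C)[C@@H]1CCC(C)=C1C=O | intermediate
4 | [(5S)-2-methyl-5-(prop-1-en-2-yl)cyclopent-1-en-1-yl]methanol | C=C(C)[C@@H]1CCC(C)=C1CO | intermediate
5 | [(1R,2S,5R)-5-methyl-2-(prop-1-en-2-yl)-6-oxabicyclo[3.1.0]hexan-1-yl]methanol | C=C(C)[C@@H]1CC[C@@]2(C)O[C@@]12CO | intermediate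
6 | methyl 2-(triphenylphosphoranylidene)acetate | COC(=O)C=P(c1ccccc1)(c1ccccc1)c1ccccc1 | starting material
7 | (1S,2S,5R)-5-methyl-2-(prop-1-en-2-yl)-6-oxabicyclo[3.1.0]hexane-1-carbaldehyde (not isolated) | C=C(C)[C@@H]1CC[C@@]2(C)O[C@@]12C=O | intermediate
8 | methyl (2E)-3-[(1S,2S,5R)-5-methyl-2-(prop-1-en-2-yl)-6-oxabicyclo[3.1.0]hexan-1-yl]prop-2-enoate | C=C(C)[C@@H]1CC[C@@]2(C)O[C@@]12/C=C/C(=O)OC | intermediate
9 | methyl (2E)-3-[(1S,2R,5R)-2-hydroxy-2-methyl-5-(prop-1-en-2-yl)cyclopentyl]prop-2-enoate | C=C(C)[C@@H]1CC[C@@](C)(O)[C@H]1/C=C/C(=O)OC | intermediate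
10 | methyl (2E)-3-[(1S,2R,5R)-2-methyl-5-(prop-1-en-2-yl)-2-(triethylsilyloxy)cyclopentyl]prop-2-enoate | C=C(C)[C@@H]1CC[C@@](C)(O[Si](CC)(CC)CC)[C@H]1/C=C/C(=O)OC | intermediate
11 | methyl 3-[(1S,2R,5R)-2-methyl-5-(prop-1-en-2-yl)-2-(triethylsilyloxy)cyclopentyl]propanoate | C=C(C)[C@@H]1CC[C@@](C)(O[Si](CC)(CC)CC)[C@H]1CCC(=O)OC | intermediate
12 | 3-methylbutan-2-one | CC(=O)C(C)C | starting material
13 | 2-methyl-7-[(1S,2R,5R)-2-methyl-5-(prop-1-en-2-yl)-2-(triethylsilyloxy)cyclopentyl]heptane-3,5-dione | C=C(C)[C@@H]1CC[C@@](C)(O[Si](CC)(CC)CC)[C@H]1CCC(=O)CC(=O)C(C)C | intermediate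
14 | dimethyl malonate | COC(=O)CC(=O)OC | starting material
15 | 1-bromo-3-methylbut-2-ene (prenyl bromide) | CC(C)=CCBr | starting material
16 | dimethyl 2-(3-methylbut-2-en-1-yl)malonate (not isolated) | COC(=O)C(CC=C(C)C)C(=O)OC | intermediate
17 | dimethyl 2,2-bis(3-methylbut-2-en-1-yl)malonate | COC(=O)C(CC=C(C)C)(CC=C(C)C)C(=O)OC | intermediate
18 | 2,2-bis(3-methylbut-2-en-1-yl)malonic acid | OC(=O)C(CC=C(C)C)(CC=C(C)C)C(=O)O | intermediate
19 | 2,2-bis(3-methylbut-2-en-1-yl)malonyl dichloride | O=C(Cl)C(CC=C(C)C)(CC=C(C)C)C(=O)Cl | intermediate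
20 | 8-methyl-4-{[(1S,2R,5R)-2-methyl-5-(prop-1-en-2-yl)-2-(triethylsilyloxy)cyclopentyl]methyl}-2,2-bis(3-methylbut-2-en-1-yl)-3,5,7-trioxononanoyl chloride (present as its lithium enolate; C4 of the chain not configurationally defined; not isolated) | C=C(C)[C@@H]1CC[C@@](C)(O[Si](CC)(CC)CC)[C@H]1CC(C(=O)CC(=O)C(C)C)C(=O)C(CC=C(C)C)(CC=C(C)C)C(=O)Cl | intermediate
21 | 3,5-dihydroxy-4-{[(1S,2R,5R)-2-methyl-5-(prop-1-en-2-yl)-2-(triethylsilyloxy)cyclopentyl]methyl}-2-(2-methylpropanoyl)-6,6-bis(3-methylbut-2-en-1-yl)cyclohexa-2,4-dien-1-one | C=C(C)[C@@H]1CC[C@@](C)(O[Si](CC)(CC)CC)[C@H]1CC1=C(O)C(CC=C(C)C)(CC=C(C)C)C(=O)C(C(=O)C(C)C)=C1O | intermediate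
22 | 3,5-dihydroxy-4-{[(1S,2R,5R)-2-hydroxy-2-methyl-5-(prop-1-en-2-yl)cyclopentyl]methyl}-2-(2-methylpropanoyl)-6,6-bis(3-methylbut-2-en-1-yl)cyclohexa-2,4-dien-1-one (CNP0290578.2) | C=C(C)[C@@H]1CC[C@@](C)(O)[C@H]1CC1=C(O)C(CC=C(C)C)(CC=C(C)C)C(=O)C(C(=O)C(C)C)=C1O | target

**Step count**

Total steps: 14 (steps 1 to 9 for the diketone, steps 10 to 12 for the dichloride, steps 13 and 14). Longest linear sequence: 11 steps (steps 1 to 9, 13, 14).

**Steps most likely to fail**

Step 13. The one-pot double acylation may lose material in four ways: proton transfer from the acidic acylation products to unreacted dianion, a second intermolecular acylation of the tethered acid chloride, O-acylation in the ring closure, and attack of the excess amide base on the dichloride. Fallback: the two bonds are made in two separate ester condensations, where O-acylation is reversible. The fallback sets out from 13 and 17. The dianion of 13 (LiN(i-Pr)2, THF, −78 to 0 °C) is acylated at its terminal carbon by diester 17, a known acylation of β-diketone dianions by esters, to give methyl 8-methyl-4-{[(1S,2R,5R)-2-methyl-5-(prop-1-en-2-yl)-2-(triethylsilyloxy)cyclopentyl]methyl}-2,2-bis(3-methylbut-2-en-1-yl)-3,5,7-trioxononanoate F1, which is isolated. An intramolecular Claisen (Dieckmann-type) condensation of this tetraketide-like ester with NaOMe in MeOH or KOt-Bu in THF, followed by acidification, should close the ring and comes back to the route at 21.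

Step 6. Palladium has to enter on the ring face that carries the isopropenyl and methyl groups, so oxidative addition may be slow; β-hydride elimination of the allylpalladium intermediate to a dienol and π–σ–π isomerisation may then compete. Fallback: the C–H bond is made by reductive cleavage of the α C–O bond of an epoxy carbonyl compound instead of allylic hydrogenolysis. The fallback sets out from epoxy aldehyde 7, isolated after the oxidation of 5. Treatment with SmI2 (divalent samarium) in THF/MeOH at −90 °C should give (1S,2R,5R)-2-hydroxy-2-methyl-5-(prop-1-en-2-yl)cyclopentane-1-carbaldehyde F2. The configuration next to the formyl group is not fixed by the mechanism here; the desired epimer is the thermodynamically preferred one (formyl trans to the isopropenyl and methyl groups, hydrogen-bonded to the cis hydroxyl). The sequence is exposed to dehydration and retro-aldol cleavage and is therefore kept cold and neutral. Wittig olefination of F2 with ylide 6 in CH2Cl2 comes back to the route at 9.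

Step 9. Proton exchange between the ketone enolate and the ester or the product may stall the condensation, and the ketone may undergo self-aldol reaction. Fallback: the ester is replaced by a more reactive acyl donor. The fallback sets out from 11. Saponification (LiOH, THF/H2O) gives 3-[(1S,2R,5R)-2-methyl-5-(prop-1-en-2-yl)-2-(triethylsilyloxy)cyclopentyl]propanoic acid F3. Carbonyldiimidazole in THF converts it into 1-(1H-imidazol-1-yl)-3-[(1S,2R,5R)-2-methyl-5-(prop-1-en-2-yl)-2-(triethylsilyloxy)cyclopentyl]propan-1-one F4. C-acylation of the lithium enolate of 12 (LiN(i-Pr)2, THF, −78 °C) with F4 comes back to the route at 13.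

**Further compounds**

F1 | step 13 | methyl 8-methyl-4-{[(1S,2R,5R)-2-methyl-5-(prop-1-en-2-yl)-2-(triethylsilyloxy)cyclopentyl]methyl}-2,2-bis(3-methylbut-2-en-1-yl)-3,5,7-trioxononanoate | C=C(C)[C@@H]1CC[C@@](C)(O[Si](CC)(CC)CC)[C@H]1CC(C(=O)CC(=O)C(C)C)C(=O)C(CC=C(C)C)(CC=C(C)C)C(=O)OC
F2 | step 6 | (1S,2R,5R)-2-hydroxy-2-methyl-5-(prop-1-en-2-yl)cyclopentane-1-carbaldehyde | C=C(C)[C@@H]1CC[C@@](C)(O)[C@H]1C=O
F3 | step 9 | 3-[(1S,2R,5R)-2-methyl-5-(prop-1-en-2-yl)-2-(triethylsilyloxy)cyclopentyl]propanoic acid | C=C(C)[C@@H]1CC[C@@](C)(O[Si](CC)(CC)CC)[C@H]1CCC(=O)O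
F4 | step 9 | 1-(1H-imidazol-1-yl)-3-[(1S,2R,5R)-2-methyl-5-(prop-1-en-2-yl)-2-(triethylsilyloxy)cyclopentyl]propan-1-one | C=C(C)[C@@H]1CC[C@@](C)(O[Si](CC)(CC)CC)[C@H]1CCC(=O)n1ccnc1
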